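**Retrosynthetic overview** (azulene numbering: C1 carries the side chain, C3a the angular methyl, C4 is CH2, C5 carries OAc, C6 the methylidene, C8a is the fusion CH)
1. The side chain comes last, by E-selective cross-metathesis and Felkin–Anh allylation of a C1 acetyl group. Until then the acetyl group is stored as an (E)-but-2-en-2-yl group.
2. The cycloheptane is opened out of a bicyclo[3.2.0]heptane by β-scission of a bridgehead alkoxy radical. The bond that breaks, C5–C8a, is not in the target.
3. Key disconnection: the cyclobutane bonds C4–C5 and C3a–C8a are made by intramolecular enone–olefin [2+2] photocycloaddition of a 2-silyloxy-3-alkylcyclopent-2-enone, which closes the cyclopentane and the cyclobutane together.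
4. Enabling feature: in the seven-membered ring, C5 and C8a are linked by two atoms on one side (C4, C3a) and by three on the other (C6, C7, C8). A C5–C8a bond therefore turns the cycloheptane into a cyclobutane fused to a cyclopentane, and the adjacent C5–O / C6=CH2 pair is the C–O / C=O pair of cyclopentane-1,2-dione.
5. The photosubstrate comes from Claisen rearrangement of an enol ether of cyclopentane-1,2-dione, with chirality transfer from a CBS-derived allylic alcohol. Ring order: cyclopentanone (bought), then cyclopentane and cyclobutane (key step), then cycloheptane (fragmentation).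

Key step: step 6

Remark: 5 is drawn as its dominant enol tautomer. The geometry of the but-2-en-2-yl group may scramble under irradiation, which has no consequence because step 12 removes that alkene.

Step 1
Reactants: 1 2-methylhexa-1,5-diene; 2 3-methylbut-3-en-2-one
Product: 3 (3E)-3,7-dimethylocta-3,7-dien-2-one
Conditions: 2 (3 equiv), second-generation Hoveyda–Grubbs catalyst (3 mol%), CH2Cl2, 40 °C
Reagents that add atoms: none
Why: Olefin cross-metathesis between the reactive monosubstituted alkene of 1 and the electron-poor 1,1-disubstituted enone 2 should pair selectively, leave the gem-disubstituted alkene of 1 untouched and give the thermodynamically preferred E trisubstituted enone.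

Step 2
Reactants: 3 (3E)-3,7-dimethylocta-3,7-dien-2-one
Product: 4 (2R,3E)-3,7-dimethylocta-3,7-dien-2-ol
Conditions: (S)-Me-CBS oxazaborolidine (15 mol%), catecholborane, toluene, −78 °C; aq. NaOH
Reagents that add atoms: none
Why: In this Corey–Bakshi–Shibata reduction the alkenyl group acts as the large and the methyl group as the small substituent, so the (S)-catalyst should give the (R)-carbinol, and catecholborane at low temperature does not hydroborate the alkenes.

Step 3
Reactants: 4 (2R,3E)-3,7-dimethylocta-3,7-dien-2-ol; 5 cyclopentane-1,2-dione (enol form)
Product: 6 2-{[(2S,3E)-3,7-dimethylocta-3,7-dien-2-yl]oxy}cyclopent-2-en-1-one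
Conditions: PPh3, DIAD, toluene, 0 °C → rt
Reagents that add atoms: none
Why: In this Mitsunobu etherification the acidic enol OH of 5 is alkylated on oxygen by SN2 displacement of the oxyphosphonium ion, which inverts the carbinol centre from R to S.

Step 4
Reactants: 6 2-{[(2S,3E)-3,7-dimethylocta-3,7-dien-2-yl]oxy}cyclopent-2-en-1-one
Product: 8 2-hydroxy-3-[(2E,4R)-3,7-dimethylocta-2,7-dien-4-yl]cyclopent-2-en-1-one, via 1,2-dione tautomer 7 (not isolated)
Conditions: o-xylene, BHT (cat.), 140 °C
Reagents that add atoms: none
Why: In this Claisen rearrangement of a 2-allyloxy enone the carbinol methyl group sits pseudo-equatorial in the cyclic transition state, so the C–O stereocentre is transferred suprafacially across the E-allyl unit to the new C–C stereocentre (R) with formation of an E alkene, and enolisation of the first-formed dione restores the enol.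

Step 5
Reactants: 8 2-hydroxy-3-[(2E,4R)-3,7-dimethylocta-2,7-dien-4-yl]cyclopent-2-en-1-one
Product: 9 2-(tert-butyldimethylsilyloxy)-3-[(2E,4R)-3,7-dimethylocta-2,7-dien-4-yl]cyclopent-2-en-1-one
Conditions: TBSCl, imidazole, DMF, rt
Reagents that add atoms: tert-butyldimethylsilyl chloride, CC(C)(C)[Si](C)(C)Cl
Why: O-silylation of the acidic enol touches no stereocentre, blocks tautomerisation and installs the bulky group that steers the next step.

Step 6
Reactants: 9 2-(tert-butyldimethylsilyloxy)-3-[(2E,4R)-3,7-dimethylocta-2,7-dien-4-yl]cyclopent-2-en-1-one
Product: 10 10-[(E)-but-2-en-2-yl]-5-(tert-butyldimethylsilyloxy)-7-methyltricyclo[5.3.0.0^1,5]decan-4-one (cis,cis-fused 5-4-5 tricycle, methyl and butenyl on the same face of the new cyclopentane)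
Conditions: hν (350 nm, Pyrex), degassed CH2Cl2 (5 mM), 0 °C
Reagents that add atoms: none
Why: Intramolecular enone–olefin [2+2] photocycloaddition: the triplet enone attacks the internal carbon of the 1,1-disubstituted alkene with its β-carbon, and after spin inversion the 1,4-biradical joins the CH2 terminus to the silyloxy-bearing α-carbon, so that both new C–C bonds arise in one operation from a monocyclic precursor. The closest known reaction type is the straight (rule of five) photocycloaddition of 3-(pent-4-enyl)cycloalk-2-enones, which is known to tolerate fully substituted enone and alkene carbons. The cyclopentane closes in the 5-exo-trig mode through the three-atom tether and the cyclobutane by recombination of the 1,4-biradical, and both new ring fusions can only be cis. The one stereocentre of 9 controls the three new ones: A(1,3) strain with the OTBS group keeps its C–H bond in the enone plane, the tether then reaches one enone face while the butenyl group covers the other, which puts the new angular methyl group on the same side of the cyclopentane as the butenyl group, and the configurations of the central quaternary carbon and of the silyloxy carbon follow from the cis fusions. The step needs straight rather than crossed regiochemistry, which the tether length secures, and reaction at the terminal alkene only, which is secured because the butenyl alkene is separated from the enone by a single atom and cannot reach a cyclobutane geometry.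

Step 7
Reactants: 10 tricyclic silyloxy ketone
Product: 11 tert-butyldimethyl({10-[(E)-but-2-en-2-yl]-7-methyl-4-methylidenetricyclo[5.3.0.0^1,5]decan-5-yl}oxy)silane
Conditions: Ph3PCH3Br, KOtBu, toluene, rt → 80 °C
Reagents that add atoms: methyltriphenylphosphonium bromide, C[P+](c1ccccc1)(c1ccccc1)c1ccccc1.[Br-]
Why: Wittig methylenation of the only carbonyl group, whose stereogenic α-carbon is quaternary and cannot epimerise, is run while the oxygen is still silylated so that no α-ketol rearrangement of the strained ring can start.

Step 8
Reactants: 11 tricyclic methylidene silyl ether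
Product: 12 10-[(E)-but-2-en-2-yl]-7-methyl-4-methylidenetricyclo[5.3.0.0^1,5]decan-5-ol
Conditions: Bu4NF, THF, rt → 45 °C
Reagents that add atoms: none
Why: Fluoride-induced desilylation frees the bridgehead cyclobutanol under non-acidic conditions, which avoids semipinacol ring expansion and touches no stereocentre.

Step 9
Reactants: 12 bridgehead allylic cyclobutanol
Product: 13 (1S,3aR,8aS)-1-[(E)-but-2-en-2-yl]-3a-methyl-6-methylideneoctahydroazulen-5(1H)-one (trans-fused)
Conditions: [Ir(dF(CF3)ppy)2(5,5'-d(CF3)bpy)]PF6 (2 mol%), 2,4,6-triisopropylbenzenethiol (20 mol%), Bu4P (MeO)2PO2 (20 mol%), PhCF3, blue LEDs, rt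
Reagents that add atoms: none
Why: In this alkoxy-radical β-scission (redox-neutral ring-opening isomerisation of a tertiary cycloalkanol by proton-coupled electron transfer) the bridgehead alkoxy radical should break the bond to the fully substituted carbon, because this releases the strain of the bicyclo[3.2.0] unit and gives a tertiary radical where the alternatives give a primary or an alkenyl radical, and the thiol should deliver hydrogen to the face opposite the angular methyl and butenyl groups, which sets the trans ring fusion at C8a.

Step 10
Reactants: 13 α-methylidene cycloheptanone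
Product: 14 (1S,3aR,5R,8aS)-1-[(E)-but-2-en-2-yl]-3a-methyl-6-methylidenedecahydroazulen-5-ol (OH syn to the angular methyl)
Conditions: iBu2AlH, CH2Cl2, −78 °C; aq. KNa tartrate
Reagents that add atoms: none
Why: In this 1,2-reduction of the enone the bulky hydride should approach the carbonyl group from the face away from the pseudo-axial, 1,3-related angular methyl group, which gives the alcohol syn to that methyl group.

Step 11
Reactants: 14 (5R)-allylic alcohol
Product: 15 (1S,3aR,5S,8aS)-1-[(E)-but-2-en-2-yl]-3a-methyl-6-methylidenedecahydroazulen-5-yl acetate
Conditions: AcOH, PPh3, DIAD, toluene, 0 °C → rt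
Reagents that add atoms: acetic acid, CC(=O)O
Why: The Mitsunobu reaction displaces the pseudo-axial oxyphosphonium group from the open opposite face, so the acetate enters with inversion and C5 takes the configuration of the target in the same operation that acylates it.

Step 12
Reactants: 15 butenyl acetate
Product: 16 (1S,3aR,5S,8aS)-1-acetyl-3a-methyl-6-methylidenedecahydroazulen-5-yl acetate
Conditions: O3 (1 equiv, titrated solution), CH2Cl2, −78 °C, Sudan Red 7B as end-point indicator; then Me2S, −78 °C → rt
Reagents that add atoms: ozone, [O-][O+]=O
Why: Ozonolysis should take the electron-rich trisubstituted alkene before the 1,1-disubstituted alkene that is deactivated by its allylic acetate, and the neutral reductive work-up leaves the stereocentre next to the new ketone untouched.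

Step 13
Reactants: 16 methyl ketone
Product: 17 (1S,3aR,5S,8aS)-1-[(2S)-2-hydroxypent-4-en-2-yl]-3a-methyl-6-methylidenedecahydroazulen-5-yl acetate
Conditions: allyl bromide, Zn dust, THF, 0 °C (allylzinc bromide preformed); then 16, −78 → −20 °C; aq. NH4Cl
Reagents that add atoms: allyl bromide, C=CCBr
Why: The allylzinc addition (Barbier-type allylation) spares the acetate, and under Felkin–Anh control, with C8a as the large, the ring CH2 as the medium and H as the small group, it should attack anti to C8a and give the (S)-tertiary alcohol, the same sense as known additions to 17-acetyl steroids.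

Step 14
Reactants: 17 homoallylic alcohol; 18 2-methylbut-3-en-2-ol
Product: 19 (1S,3aR,5S,8aS)-1-[(2S,4E)-2,6-dihydroxy-6-methylhept-4-en-2-yl]-3a-methyl-6-methylidenedecahydroazulen-5-yl acetate (target)
Conditions: 18 (5 equiv), second-generation Hoveyda–Grubbs catalyst (5 mol%), CH2Cl2, 40 °C
Reagents that add atoms: none
Why: Olefin cross-metathesis of the terminal alkene with the unprotected tertiary allylic alcohol is a well-matched pairing that should give the E alkene, while the hindered ring methylidene group stays inert.

**Compound list**
1 | 2-methylhexa-1,5-diene | C=CCCC(C)=C | starting material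
2 | 3-methylbut-3-en-2-one | CC(=O)C(C)=C | starting material
3 | (3E)-3,7-dimethylocta-3,7-dien-2-one | CC(=O)/C(C)=C/CCC(C)=C | intermediate
4 | (2R,3E)-3,7-dimethylocta-3,7-dien-2-ol | C[C@@H](O)/C(C)=C/CCC(C)=C | intermediate
5 | cyclopentane-1,2-dione (enol form, 2-hydroxycyclopent-2-en-1-one) | O=C1CCC=C1O | starting material
6 | 2-{[(2S,3E)-3,7-dimethylocta-3,7-dien-2-yl]oxy}cyclopent-2-en-1-one | C[C@H](OC1=CCCC1=O)/C(C)=C/CCC(C)=C | intermediate
7 | 1,2-dione tautomer of 8 (first Claisen product, not isolated) | O=C1CC[C@@H]([C@@H](/C(C)=C/C)CCC(C)=C)C1=O | intermediate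
8 | 2-hydroxy-3-[(2E,4R)-3,7-dimethylocta-2,7-dien-4-yl]cyclopent-2-en-1-one | O=C1CCC([C@@H](/C(C)=C/C)CCC(C)=C)=C1O | intermediate
9 | 2-(tert-butyldimethylsilyloxy)-3-[(2E,4R)-3,7-dimethylocta-2,7-dien-4-yl]cyclopent-2-en-1-one | O=C1CCC([C@@H](/C(C)=C/C)CCC(C)=C)=C1O[Si](C)(C)C(C)(C)C | intermediate
10 | 10-[(E)-but-2-en-2-yl]-5-(tert-butyldimethylsilyloxy)-7-methyltricyclo[5.3.0.0^1,5]decan-4-one, cis,cis-fused, methyl and butenyl syn | O=C1CC[C@@]23[C@@H](/C(C)=C/C)CC[C@]2(C)C[C@@]13O[Si](C)(C)C(C)(C)C | intermediate
11 | 4-methylidene analogue of 10 (silyl ether) | C=C1CC[C@@]23[C@@H](/C(C)=C/C)CC[C@]2(C)C[C@@]13O[Si](C)(C)C(C)(C)C | intermediate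
12 | 10-[(E)-but-2-en-2-yl]-7-methyl-4-methylidenetricyclo[5.3.0.0^1,5]decan-5-ol | C=C1CC[C@@]23[C@@H](/C(C)=C/C)CC[C@]2(C)C[C@@]13O | intermediate
13 | (1S,3aR,8aS)-1-[(E)-but-2-en-2-yl]-3a-methyl-6-methylideneoctahydroazulen-5(1H)-one | C=C1CC[C@H]2[C@@H](/C(C)=C/C)CC[C@]2(C)CC1=O | intermediate
14 | (1S,3aR,5R,8aS)-1-[(E)-but-2-en-2-yl]-3a-methyl-6-methylidenedecahydroazulen-5-ol | C=C1CC[C@H]2[C@@H](/C(C)=C/C)CC[C@]2(C)C[C@H]1O | intermediate
15 | (1S,3aR,5S,8aS)-1-[(E)-but-2-en-2-yl]-3a-methyl-6-methylidenedecahydroazulen-5-yl acetate | C=C1CC[C@H]2[C@@H](/C(C)=C/C)CC[C@]2(C)C[C@@H]1OC(C)=O | intermediate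
16 | (1S,3aR,5S,8aS)-1-acetyl-3a-methyl-6-methylidenedecahydroazulen-5-yl acetate | C=C1CC[C@H]2[C@@H](C(C)=O)CC[C@]2(C)C[C@@H]1OC(C)=O | intermediate
17 | (1S,3aR,5S,8aS)-1-[(2S)-2-hydroxypent-4-en-2-yl]-3a-methyl-6-methylidenedecahydroazulen-5-yl acetate | C=C1CC[C@H]2[C@@H]([C@@](C)(O)CC=C)CC[C@]2(C)C[C@@H]1OC(C)=O | intermediate
18 | 2-methylbut-3-en-2-ol | C=CC(C)(C)O | starting material
19 | (1S,3aR,5S,8aS)-1-[(2S,4E)-2,6-dihydroxy-6-methylhept-4-en-2-yl]-3a-methyl-6-methylidenedecahydroazulen-5-yl acetate | C=C1CC[C@H]2[C@@H]([C@@](C)(O)C/C=C/C(C)(C)O)CC[C@]2(C)C[C@@H]1OC(C)=O | target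

Total step count: 14. Longest linear sequence: 14 steps (from 1 or 2 to 19).

**Steps most likely to fail**

Step 9.
- What may go wrong: back electron transfer without productive O–H activation; β-scission toward the CH2 carbon; conjugate addition of the thiol to the α-methylidene ketone as it forms; or oxidation of the trisubstituted alkene by the excited photocatalyst.
- Fallback: the ring opening and the hydrogen delivery are separated into an oxidative and a reductive event. Setting out from 12, a hypoiodite fragmentation (PhI(OAc)2, I2, CH2Cl2, visible light, 0 °C) should open the same bond and trap the tertiary radical as the 8a-iodo ketone F1. Radical deiodination of F1 ((Me3Si)3SiH, Et3B, air, toluene, −20 °C) should then place hydrogen on the face away from the methyl and butenyl groups. The route is rejoined at 13.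

Step 6.
- What may go wrong: attack on the wrong enone face if A(1,3) control erodes in the twisted triplet, or radiationless decay through the nearby butenyl group that slows the cycloaddition until decomposition competes.
- Fallback: facial control moves from the substrate to a catalyst. Setting out from 9, the enone is bound to a proline-derived B-aryl oxazaborolidine activated by AlBr3 (CH2Cl2, −70 °C). This shifts its absorption, so that irradiation at 366 nm excites only the complex, and the catalyst enantiomer matched to the substrate shields the unwanted face. The route is rejoined at 10. New compounds on this way: none F0.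

Step 11 (together with the facial outcome of step 10, on which it depends).
- What may go wrong: hydride delivery from both faces in step 10, or allylic transposition (SN2') and elimination during the Mitsunobu displacement.
- Fallback: reagent-controlled reduction followed by acylation with retention. Setting out from 13, Corey–Bakshi–Shibata reduction with the (R)-oxazaborolidine and catecholborane (toluene, −78 °C) should give the (5S)-allylic alcohol F2. Plain acetylation (Ac2O, pyridine, DMAP, CH2Cl2, 0 °C) then rejoins the route at 15.

**Further compounds**
F1 | step 9 | 8a-iodo-1-[(E)-but-2-en-2-yl]-3a-methyl-6-methylideneoctahydroazulen-5(1H)-one (iodine anti to the angular methyl) | C=C1CC[C@@]2(I)[C@@H](/C(C)=C/C)CC[C@]2(C)CC1=O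
F0 | step 6 | none | none
F2 | step 11 | (1S,3aR,5S,8aS)-1-[(E)-but-2-en-2-yl]-3a-methyl-6-methylidenedecahydroazulen-5-ol | C=C1CC[C@H]2[C@@H](/C(C)=C/C)CC[C@]2(C)C[C@@H]1O
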